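**Retrosynthetic overview**

- Metachromin B 28 ⇐ 27 ⇐ 26 (O-methylation at C6, removal of the C5 sulfonate). 26 ⇐ spirodienone 25 by a 1,2-shift of C4 from C8a to C4a (dienone–phenol ring expansion of the five-membered O-ring to the pyran). 25 ⇐ Z-alkenyl phenol 24 by oxidative spirocyclisation.
- Enabling feature: C8a, the benzene carbon that carries the pyran oxygen O1, is para to the C6 oxygen. Its neighbours are C4a (unsubstituted) and C8 (methoxylated). A C6 phenol can therefore be dearomatised at C8a with O1 and C4 both on that carbon, and C4 can only end up on C4a.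
- 24 ⇐ aryl iodide 22 + tertiary propargylic alcohol 17 (Sonogashira coupling, semi-hydrogenation). C2 of the chromene is set in 15 by Sharpless epoxidation, and its C–O bond is never broken afterwards.
- 17 ⇐ alkyne 11 ⇐ octalone 7 (epoxidation, Eschenmoser–Tanabe fragmentation, methylenation). 7 ⇐ 2,6-dimethylcyclohexanone + methyl vinyl ketone (auxiliary-controlled Michael addition, Robinson annulation under equilibrating conditions for the trans ring methyls).
- Ring order: cyclohexane bought, its stereocentres fixed inside a temporary second carbocycle (closed in step 3, cut in step 5); benzene ring bought; five-membered oxaspiro ring and then the six-membered pyran from it, both in step 16.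

Key step: step 16

Assumption: the (S)-1-phenylethylamine imine of 2,6-dimethylcyclohexanone is taken to show the same sense of induction as that of 2-methylcyclohexanone; if the opposite sense were found, the (R)-amine would be used with no other change.

**Route**

Step 1
Reactants: 1 2,6-dimethylcyclohexan-1-one (cis/trans mixture); 2 (S)-1-phenylethylamine
Product: 3 (S)-N-(1-phenylethyl)-2,6-dimethylcyclohexan-1-imine (isomer mixture)
Conditions: TsOH·H2O (cat.), toluene, reflux, Dean–Stark
Reagents that add atoms: none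
Why: Acid-catalysed imine condensation with azeotropic removal of water should give the imine, whose secondary enamine tautomer is the nucleophile of step 2 and whose (S)-1-phenylethyl group is the source of asymmetry.

Step 2
Reactants: 3 imine; 4 methyl vinyl ketone
Product: 6 (2R)-2,6-dimethyl-2-(3-oxobutyl)cyclohexan-1-one (either C6 epimer), via Michael-adduct imine 5 (not isolated)
Conditions: THF, 25 °C, 72 h; then 10% aq AcOH, 25 °C
Reagents that add atoms: water, O
Why: Auxiliary-controlled aza-ene-type Michael addition of the secondary enamine to the enone (deracemising alkylation of a chiral imine) should place the chain on the enamine face away from the phenyl group and set the quaternary carbon as (R); the C6 methyl is left uncontrolled here and is corrected in step 3, and hydrolysis frees the diketone and the amine.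

Step 3
Reactants: 6 diketone
Product: 7 (4aR,8R)-4a,8-dimethyl-4,4a,5,6,7,8-hexahydronaphthalen-2(3H)-one
Conditions: NaOMe (0.3 equiv), MeOH, 65 °C
Reagents that add atoms: none
Why: Robinson-type intramolecular aldol condensation; under the equilibrating conditions C8 should epimerise through the extended dienolate to the trans-dimethyl octalone, in which the C8 methyl is equatorial and avoids the syn-diaxial contact with the angular methyl that the cis isomer would have.

Step 4
Reactants: 7 octalone
Product: 8 (4aR,8R)-1,8a-epoxy-4a,8-dimethyloctahydronaphthalen-2(1H)-one (both epoxide faces)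
Conditions: 30% H2O2, NaOH (cat.), MeOH, 0 → 25 °C
Reagents that add atoms: hydrogen peroxide, OO
Why: Weitz–Scheffer nucleophilic epoxidation of the enone; the facial outcome is irrelevant because both epoxide carbons lose their configuration in step 5.

Step 5
Reactants: 8 epoxy ketone
Product: 10 (2R,6R)-2-(but-3-yn-1-yl)-2,6-dimethylcyclohexan-1-one, via tosylhydrazone 9 (not isolated)
Conditions: TsNHNH2, AcOH/CH2Cl2 (1:1), −20 → 25 °C
Reagents that add atoms: p-toluenesulfonyl hydrazide, Cc1ccc(cc1)S(=O)(=O)NN (its atoms remain in 9 only)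
Why: Eschenmoser–Tanabe fragmentation of the α,β-epoxy ketone tosylhydrazone cuts the C1–C8a bond and should give the ring ketone and the terminal alkyne without touching either stereocentre, the weakly acidic, cold medium being chosen to avoid enolisation towards C6.

Step 6
Reactants: 10 alkynyl ketone
Product: 11 (1R,3R)-1-(but-3-yn-1-yl)-1,3-dimethyl-2-methylidenecyclohexane
Conditions: Zn, CH2Br2, TiCl4, THF/CH2Cl2, 0 → 25 °C
Reagents that add atoms: dibromomethane, BrCBr
Why: Takai–Lombardo methylenation uses a non-basic titanium-activated geminal dizinc reagent that is suited to hindered ketones and should leave the epimerisable α-stereocentre and the terminal alkyne untouched.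

Step 7
Reactants: 11 alkyne
Product: 14 (2E)-5-[(1R,3R)-1,3-dimethyl-2-methylidenecyclohexyl]-3-methylpent-2-en-1-ol, via alkenylalane 12 (not isolated), via lithium alanate 13 (not isolated)
Conditions: Me3Al, Cp2ZrCl2 (25 mol%), CH2Cl2, 25 °C; then n-BuLi, THF, −78 °C; (CH2O)n, −78 → 25 °C
Reagents that add atoms: trimethylaluminium, C[Al](C)C; formaldehyde (from paraformaldehyde), C=O; n-butyllithium, [Li]CCCC (its atoms remain in 13 only)
Why: Zirconium-catalysed syn-carboalumination (Negishi) puts methyl on the internal and aluminium on the terminal alkyne carbon, and hydroxymethylation of the derived alanate with retention should give the (E)-trisubstituted allylic alcohol; the hindered 1,1-disubstituted alkene does not carbometalate.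

Step 8
Reactants: 14 allylic alcohol
Product: 15 [(2S,3S)-3-{2-[(1R,3R)-1,3-dimethyl-2-methylidenecyclohexyl]ethyl}-3-methyloxiran-2-yl]methanol
Conditions: Ti(OiPr)4 (10 mol%), L-(+)-diethyl tartrate (12 mol%), t-BuOOH, 4 Å MS, CH2Cl2, −20 °C
Reagents that add atoms: tert-butyl hydroperoxide, CC(C)(C)OO
Why: Sharpless asymmetric epoxidation; L-(+)-tartrate should deliver oxygen to the face that gives the (2S,3S)-epoxide, as for other (E)-3-methylalk-2-en-1-ols, so the future C2 of the chromene is set by reagent control, and the exocyclic alkene, which has no directing hydroxyl, is not epoxidised.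

Step 9
Reactants: 15 epoxy alcohol
Product: 16 (2R,3S)-2-(chloromethyl)-3-{2-[(1R,3R)-1,3-dimethyl-2-methylidenecyclohexyl]ethyl}-3-methyloxirane
Conditions: PPh3, CCl4, NaHCO3, reflux
Reagents that add atoms: tetrachloromethane, ClC(Cl)(Cl)Cl
Why: Appel chlorination of the primary alcohol under buffered neutral conditions should leave the epoxide closed (the descriptor at C2 changes only because chlorine raises the priority of the CH2 group).

Step 10
Reactants: 16 epoxy chloride
Product: 17 (3S)-5-[(1R,3R)-1,3-dimethyl-2-methylidenecyclohexyl]-3-methylpent-1-yn-3-ol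
Conditions: n-BuLi (3.2 equiv), THF, −78 → −30 °C; aq NH4Cl
Reagents that add atoms: none
Why: Base-induced double elimination of the 2,3-epoxy chloride (epoxide-opening β-elimination, then loss of chloride) should give the tertiary propargylic alcohol; the C–O bond at the tertiary carbon is never broken, so its configuration is retained.

Step 11
Reactants: 18 2-bromo-4-methoxyphenol
Product: 19 2-bromo-4-methoxyphenyl 4-methylbenzenesulfonate
Conditions: TsCl, Et3N, DMAP (cat.), CH2Cl2, 0 → 25 °C
Reagents that add atoms: p-toluenesulfonyl chloride, Cc1ccc(cc1)S(=O)(=O)Cl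
Why: O-sulfonylation of the phenol; the sulfonate protects the future C5 oxygen, does not migrate to a neighbouring oxygen and makes its ring carbon a poor site for nucleophilic attack in step 16.

Step 12
Reactants: 19 aryl bromide
Product: 21 2-hydroxy-4-methoxyphenyl 4-methylbenzenesulfonate, via arylboronate 20 (not isolated)
Conditions: B2pin2, Pd(dppf)Cl2 (3 mol%), KOAc, dioxane, 85 °C; then NaBO3·4H2O, THF/H2O, 25 °C
Reagents that add atoms: bis(pinacolato)diboron, CC1(C)OB(OC1(C)C)B1OC(C)(C)C(C)(C)O1 (its atoms remain in 20 only); sodium perborate, [Na+].[O-]OB=O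
Why: Miyaura borylation of the C–Br bond followed by oxidation of the C–B bond in the same flask should install the second hydroxyl, the aryl sulfonate being inert to both operations.

Step 13
Reactants: 21 phenol
Product: 22 2-hydroxy-5-iodo-4-methoxyphenyl 4-methylbenzenesulfonate
Conditions: N-iodosuccinimide, MeCN, 0 °C
Reagents that add atoms: N-iodosuccinimide, O=C1CCC(=O)N1I
Why: Electrophilic aromatic iodination should occur at the position para to the free hydroxyl and ortho to the methoxy group, which is the most activated and least hindered site.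

Step 14
Reactants: 17 propargylic alcohol; 22 aryl iodide
Product: 23 2-hydroxy-5-{(3S)-3-hydroxy-5-[(1R,3R)-1,3-dimethyl-2-methylidenecyclohexyl]-3-methylpent-1-yn-1-yl}-4-methoxyphenyl 4-methylbenzenesulfonate
Conditions: Pd(PPh3)2Cl2 (3 mol%), CuI (5 mol%), Et3N, THF, 40 °C
Reagents that add atoms: none
Why: Sonogashira coupling of the terminal alkyne with the aryl iodide tolerates the free phenol and tertiary alcohol and does not touch the aryl sulfonate.

Step 15
Reactants: 23 aryl alkyne
Product: 24 2-hydroxy-5-{(1Z,3S)-3-hydroxy-5-[(1R,3R)-1,3-dimethyl-2-methylidenecyclohexyl]-3-methylpent-1-en-1-yl}-4-methoxyphenyl 4-methylbenzenesulfonate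
Conditions: H2 (1 atm), Pd/CaCO3 poisoned with Pb(OAc)2, quinoline, EtOAc, 25 °C
Reagents that add atoms: none
Why: Lindlar semi-hydrogenation adds hydrogen syn to the alkyne and should give the Z alkene, while the hindered 1,1-disubstituted alkene is reduced much more slowly; 24 is used at once because p-hydroxystyryl carbinols lose water easily.

Step 16
Reactants: 24 Z-alkenyl phenol
Product: 26 (2S)-2-{2-[(1R,3R)-1,3-dimethyl-2-methylidenecyclohexyl]ethyl}-6-hydroxy-8-methoxy-2-methyl-2H-chromen-5-yl 4-methylbenzenesulfonate, via spirodienone 25 (not isolated)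
Conditions: PhI(OAc)2, 2,6-di-tert-butyl-4-methylpyridine, CH2Cl2/CF3CH2OH, −40 °C; then BF3·OEt2, −78 → −30 °C
Reagents that add atoms: none
Why: PhI(OAc)2 oxidises the C6 phenol through an aryloxy-λ3-iodane, and the tertiary hydroxyl, held next to the para carbon C8a by the Z alkene, attacks that ipso carbon (5-exo closure) to give the 1-oxaspiro[4.5]deca-3,6,9-trien-8-one 25, a known hypervalent-iodine dearomatising spiroetherification. BF3 activation of the dienone carbonyl then triggers a dienone–phenol rearrangement: the alkenyl carbon C4 shifts from C8a to C4a, the cation left at C8a is an oxocarbenium ion stabilised by O1, and loss of the C4a proton restores the arene, so the six-membered pyran arises by ring expansion of the five-membered spiro ring and not by a closure of its own. No new stereocentre survives: the spiro carbon is transient and both its epimers converge, while C2 keeps its configuration because none of its four bonds is broken. The step needs carbon and not oxygen to migrate, and to C4a and not to C8: an sp2 carbon migrates more readily than an ether oxygen and leaves the better stabilised cation, and C4a is the only neighbour of C8a that bears hydrogen, so a shift to the methoxylated C8 is reversible and unproductive. Attack at the para carbon is secured by the five-membered intramolecular geometry and by the electron-poor sulfonate on the ortho carbon C5, and the hindered pyridine base takes up stray protons so that neither the exocyclic methylene nor the tertiary allylic ether should be ionised.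

Step 17
Reactants: 26 6-hydroxychromene
Product: 27 (2S)-2-{2-[(1R,3R)-1,3-dimethyl-2-methylidenecyclohexyl]ethyl}-6,8-dimethoxy-2-methyl-2H-chromen-5-yl 4-methylbenzenesulfonate
Conditions: MeI, K2CO3, acetone, 25 °C
Reagents that add atoms: iodomethane, CI
Why: Williamson O-methylation of the only free phenol; the neighbouring oxygen is blocked as a sulfonate, which does not migrate under these mild conditions.

Step 18
Reactants: 27 aryl sulfonate
Product: 28 metachromin B, (2S)-2-{2-[(1R,3R)-1,3-dimethyl-2-methylidenecyclohexyl]ethyl}-6,8-dimethoxy-2-methyl-2H-chromen-5-ol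
Conditions: KOH, EtOH/H2O, 70 °C, Ar; then aq NH4Cl
Reagents that add atoms: none
Why: Hydroxide attack at sulfur cleaves the aryl sulfonate (S–O cleavage) and should free the C5 phenol; the chromene, the tertiary ether and the exocyclic alkene are stable to base, and air is excluded because the product is an electron-rich phenol.

**Compound list**

1 | 2,6-dimethylcyclohexan-1-one (cis/trans mixture) | CC1CCCC(C)C1=O | starting material
2 | (S)-1-phenylethylamine | C[C@H](N)c1ccccc1 | starting material
3 | (S)-N-(1-phenylethyl)-2,6-dimethylcyclohexan-1-imine | C[C@H](N=C1C(C)CCCC1C)c1ccccc1 | intermediate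
4 | methyl vinyl ketone (but-3-en-2-one) | C=CC(C)=O | starting material
5 | (S)-1-phenylethyl imine (ring C=N) of (2R)-2,6-dimethyl-2-(3-oxobutyl)cyclohexan-1-one | C[C@H](N=C1C(C)CCC[C@]1(C)CCC(C)=O)c1ccccc1 | intermediate (not isolated)
6 | (2R)-2,6-dimethyl-2-(3-oxobutyl)cyclohexan-1-one (either C6 epimer) | O=C1C(C)CCC[C@]1(C)CCC(C)=O | intermediate
7 | (4aR,8R)-4a,8-dimethyl-4,4a,5,6,7,8-hexahydronaphthalen-2(3H)-one | O=C1C=C2[C@H](C)CCC[C@]2(C)CC1 | intermediate
8 | (4aR,8R)-1,8a-epoxy-4a,8-dimethyloctahydronaphthalen-2(1H)-one (both epoxide faces) | O=C1C2OC23[C@H](C)CCC[C@]3(C)CC1 | intermediate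
9 | p-toluenesulfonylhydrazone of 8 | Cc1ccc(cc1)S(=O)(=O)NN=C1C2OC23[C@H](C)CCC[C@]3(C)CC1 | intermediate (not isolated)
10 | (2R,6R)-2-(but-3-yn-1-yl)-2,6-dimethylcyclohexan-1-one | O=C1[C@H](C)CCC[C@]1(C)CCC#C | intermediate
11 | (1R,3R)-1-(but-3-yn-1-yl)-1,3-dimethyl-2-methylidenecyclohexane | C=C1[C@H](C)CCC[C@]1(C)CCC#C | intermediate
12 | {(1E)-4-[(1R,3R)-1,3-dimethyl-2-methylidenecyclohexyl]-2-methylbut-1-en-1-yl}dimethylalane | C=C1[C@H](C)CCC[C@]1(C)CC/C(C)=C/[Al](C)C | intermediate (not isolated)
13 | lithium butyl(dimethyl)alanate of 12 | C=C1[C@H](C)CCC[C@]1(C)CC/C(C)=C/[Al-](C)(C)CCCC.[Li+] | intermediate (not isolated)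
14 | (2E)-5-[(1R,3R)-1,3-dimethyl-2-methylidenecyclohexyl]-3-methylpent-2-en-1-ol | C=C1[C@H](C)CCC[C@]1(C)CC/C(C)=C/CO | intermediate
15 | [(2S,3S)-3-{2-[(1R,3R)-1,3-dimethyl-2-methylidenecyclohexyl]ethyl}-3-methyloxiran-2-yl]methanol | C=C1[C@H](C)CCC[C@]1(C)CC[C@]2(C)O[C@H]2CO | intermediate
16 | (2R,3S)-2-(chloromethyl)-3-{2-[(1R,3R)-1,3-dimethyl-2-methylidenecyclohexyl]ethyl}-3-methyloxirane | C=C1[C@H](C)CCC[C@]1(C)CC[C@]2(C)O[C@H]2CCl | intermediate
17 | (3S)-5-[(1R,3R)-1,3-dimethyl-2-methylidenecyclohexyl]-3-methylpent-1-yn-3-ol | C=C1[C@H](C)CCC[C@]1(C)CC[C@](C)(O)C#C | intermediate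
18 | 2-bromo-4-methoxyphenol | COc1ccc(O)c(Br)c1 | starting material
19 | 2-bromo-4-methoxyphenyl 4-methylbenzenesulfonate | COc1ccc(OS(=O)(=O)c2ccc(C)cc2)c(Br)c1 | intermediate
20 | 4-methoxy-2-(4,4,5,5-tetramethyl-1,3,2-dioxaborolan-2-yl)phenyl 4-methylbenzenesulfonate | COc1ccc(OS(=O)(=O)c2ccc(C)cc2)c(c1)B1OC(C)(C)C(C)(C)O1 | intermediate (not isolated)
21 | 2-hydroxy-4-methoxyphenyl 4-methylbenzenesulfonate | COc1ccc(OS(=O)(=O)c2ccc(C)cc2)c(O)c1 | intermediate
22 | 2-hydroxy-5-iodo-4-methoxyphenyl 4-methylbenzenesulfonate | COc1cc(O)c(OS(=O)(=O)c2ccc(C)cc2)cc1I | intermediate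
23 | 2-hydroxy-5-{(3S)-3-hydroxy-5-[(1R,3R)-1,3-dimethyl-2-methylidenecyclohexyl]-3-methylpent-1-yn-1-yl}-4-methoxyphenyl 4-methylbenzenesulfonate | C=C1[C@H](C)CCC[C@]1(C)CC[C@](C)(O)C#Cc1cc(OS(=O)(=O)c2ccc(C)cc2)c(O)cc1OC | intermediate
24 | 2-hydroxy-5-{(1Z,3S)-3-hydroxy-5-[(1R,3R)-1,3-dimethyl-2-methylidenecyclohexyl]-3-methylpent-1-en-1-yl}-4-methoxyphenyl 4-methylbenzenesulfonate | C=C1[C@H](C)CCC[C@]1(C)CC[C@](C)(O)/C=C\c1cc(OS(=O)(=O)c2ccc(C)cc2)c(O)cc1OC | intermediate
25 | (2S)-2-{2-[(1R,3R)-1,3-dimethyl-2-methylidenecyclohexyl]ethyl}-6-methoxy-2-methyl-8-oxo-1-oxaspiro[4.5]deca-3,6,9-trien-9-yl 4-methylbenzenesulfonate (both C5 epimers) | C=C1[C@H](C)CCC[C@]1(C)CC[C@]2(C)OC3(C=C2)C(OC)=CC(=O)C(OS(=O)(=O)c4ccc(C)cc4)=C3 | intermediate (not isolated)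
26 | (2S)-2-{2-[(1R,3R)-1,3-dimethyl-2-methylidenecyclohexyl]ethyl}-6-hydroxy-8-methoxy-2-methyl-2H-chromen-5-yl 4-methylbenzenesulfonate | C=C1[C@H](C)CCC[C@]1(C)CC[C@@]1(C)C=Cc2c(OS(=O)(=O)c3ccc(C)cc3)c(O)cc(OC)c2O1 | intermediate
27 | (2S)-2-{2-[(1R,3R)-1,3-dimethyl-2-methylidenecyclohexyl]ethyl}-6,8-dimethoxy-2-methyl-2H-chromen-5-yl 4-methylbenzenesulfonate | C=C1[C@H](C)CCC[C@]1(C)CC[C@@]1(C)C=Cc2c(OS(=O)(=O)c3ccc(C)cc3)c(OC)cc(OC)c2O1 | intermediate
28 | metachromin B, (2S)-2-{2-[(1R,3R)-1,3-dimethyl-2-methylidenecyclohexyl]ethyl}-6,8-dimethoxy-2-methyl-2H-chromen-5-ol | C=C1[C@H](C)CCC[C@]1(C)CC[C@@]1(C)C=Cc2c(O)c(OC)cc(OC)c2O1 | target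

**Step count and risks**

Total step count: 18. Longest linear sequence: 15 steps (steps 1–10 and 14–18); steps 11–13 make the aryl iodide 22.

Steps most likely to fail:

Step 16. The rearrangement may be defeated by heterolysis of the tertiary allylic C2–O bond (loss of configuration at C2), by migration of oxygen instead of carbon, or by acid-promoted isomerisation of the exocyclic alkene. The fallback closes the pyran without a spirocycle, by palladium-catalysed aryl ether formation; it sets out from 17 and comes back at 28. Commercial 2,4-dimethoxyphenol F1 would be brominated (N-bromosuccinimide, MeCN) para to the C2 methoxy group to give 5-bromo-2,4-dimethoxyphenol F2. Iodination ortho to the hydroxyl (N-iodosuccinimide, TsOH cat.) would give 3-bromo-2-iodo-4,6-dimethoxyphenol F3, and silylation (iPr3SiOTf, 2,6-lutidine) the silyl ether (3-bromo-2-iodo-4,6-dimethoxyphenoxy)tri(propan-2-yl)silane F4. Sonogashira coupling of 17 at the C–I bond of F4 (Pd(PPh3)2Cl2, CuI, Et3N) would give (3S)-1-{2-bromo-3,5-dimethoxy-6-[tri(propan-2-yl)silyloxy]phenyl}-5-[(1R,3R)-1,3-dimethyl-2-methylidenecyclohexyl]-3-methylpent-1-yn-3-ol F5. Semi-hydrogenation (H2, Pd/CaCO3 poisoned with Pb(OAc)2, quinoline) would give the corresponding (1Z)-pent-1-en-3-ol F6. Intramolecular C–O coupling of its tertiary alcohol with the aryl bromide (Pd(OAc)2, 2-(di-tert-butylphosphino)-1,1'-binaphthyl, Cs2CO3, toluene, 80 °C) would give {[(2S)-2-{2-[(1R,3R)-1,3-dimethyl-2-methylidenecyclohexyl]ethyl}-6,8-dimethoxy-2-methyl-2H-chromen-5-yl]oxy}tri(propan-2-yl)silane F7. Bu4NF in THF would then release 28.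

Step 6. Methylenation of the doubly α-branched ketone may be slow, and the α-stereocentre may epimerise if the reaction has to be forced. The fallback is a Peterson olefination; it sets out from 10 and comes back at 11. Addition of (trimethylsilyl)methyllithium activated with CeCl3 (excess, since the alkyne C–H consumes one equivalent) would give (2R,6R)-2-(but-3-yn-1-yl)-2,6-dimethyl-1-[(trimethylsilyl)methyl]cyclohexan-1-ol F8, and KH in THF would eliminate it to 11.

Step 15. Semi-hydrogenation may run on to the alkane or touch the exocyclic alkene, or the Z geometry may be eroded. The fallback is hydrosilylation followed by protodesilylation; it sets out from 23 and comes back at 24. Platinum-catalysed syn-hydrosilylation with benzyldimethylsilane (Pt2[(CH2=CHSiMe2)2O]3, THF) would give 5-{(1E,3S)-1-[benzyl(dimethyl)silyl]-3-hydroxy-5-[(1R,3R)-1,3-dimethyl-2-methylidenecyclohexyl]-3-methylpent-1-en-1-yl}-2-hydroxy-4-methoxyphenyl 4-methylbenzenesulfonate F9 (its regioisomer converges). Bu4NF would then replace silicon by hydrogen with retention of alkene geometry to give 24.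

**Further compounds**

F1 | step 16 | 2,4-dimethoxyphenol | COc1ccc(O)c(OC)c1
F2 | step 16 | 5-bromo-2,4-dimethoxyphenol | COc1cc(OC)c(Br)cc1O
F3 | step 16 | 3-bromo-2-iodo-4,6-dimethoxyphenol | COc1cc(OC)c(Br)c(I)c1O
F4 | step 16 | (3-bromo-2-iodo-4,6-dimethoxyphenoxy)tri(propan-2-yl)silane | COc1cc(OC)c(Br)c(I)c1O[Si](C(C)C)(C(C)C)C(C)C
F5 | step 16 | (3S)-1-{2-bromo-3,5-dimethoxy-6-[tri(propan-2-yl)silyloxy]phenyl}-5-[(1R,3R)-1,3-dimethyl-2-methylidenecyclohexyl]-3-methylpent-1-yn-3-ol | C=C1[C@H](C)CCC[C@]1(C)CC[C@](C)(O)C#Cc1c(Br)c(OC)cc(OC)c1O[Si](C(C)C)(C(C)C)C(C)C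
F6 | step 16 | (1Z,3S)-1-{2-bromo-3,5-dimethoxy-6-[tri(propan-2-yl)silyloxy]phenyl}-5-[(1R,3R)-1,3-dimethyl-2-methylidenecyclohexyl]-3-methylpent-1-en-3-ol | C=C1[C@H](C)CCC[C@]1(C)CC[C@](C)(O)/C=C\c1c(Br)c(OC)cc(OC)c1O[Si](C(C)C)(C(C)C)C(C)C
F7 | step 16 | {[(2S)-2-{2-[(1R,3R)-1,3-dimethyl-2-methylidenecyclohexyl]ethyl}-6,8-dimethoxy-2-methyl-2H-chromen-5-yl]oxy}tri(propan-2-yl)silane | C=C1[C@H](C)CCC[C@]1(C)CC[C@@]1(C)C=Cc2c(O[Si](C(C)C)(C(C)C)C(C)C)c(OC)cc(OC)c2O1
F8 | step 6 | (2R,6R)-2-(but-3-yn-1-yl)-2,6-dimethyl-1-[(trimethylsilyl)methyl]cyclohexan-1-ol (either C1 epimer) | C[Si](C)(C)CC1(O)[C@H](C)CCC[C@]1(C)CCC#C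
F9 | step 15 | 5-{(1E,3S)-1-[benzyl(dimethyl)silyl]-3-hydroxy-5-[(1R,3R)-1,3-dimethyl-2-methylidenecyclohexyl]-3-methylpent-1-en-1-yl}-2-hydroxy-4-methoxyphenyl 4-methylbenzenesulfonate | C=C1[C@H](C)CCC[C@]1(C)CC[C@](C)(O)/C=C(\c1cc(OS(=O)(=O)c2ccc(C)cc2)c(O)cc1OC)[Si](C)(C)Cc1ccccc1
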